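Readings and results are calculated for substances that don't exist.

**Minutes on the ash flask**

A one-step world, first order in Xb, asks the birch run to go 1.50 times as fast as the oak run at equal Xp made, and the meeting started by testing that.

| flask | Xa | Xb | time |
|---|---|---|---|
| oak | 0.100 M | 0.200 M |  |
| birch | 0.100 M | 0.300 M |  |
| ash | 0.400 M | 0.800 M | 11 h |

| run | time / h | [Xp] / M |
|---|---|---|
| oak run | 0.44 | 0.0071 |
| oak run | 0.75 | 0.0123 |
| oak run | 1.3 | 0.0223 |
| oak run | 2.2 | 0.0318 |
| oak run | 3.8 | 0.0472 |
| oak run | 6.4 | 0.0659 |
| oak run | 11 | 0.0817 |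
| birch run | 0.44 | 0.0089 |
| birch run | 0.75 | 0.0157 |
| birch run | 1.3 | 0.0259 |
| birch run | 2.2 | 0.0385 |
| birch run | 3.8 | 0.0560 |
| birch run | 6.4 | 0.0754 |
| birch run | 11 | 0.0916 |

(each reading ± 0.001 M)

- Overall: Xa + Xb -> Xp.
- Constant volume, constant temperature.
- "The second partner" is Xb.
- An order is taken over about fifteen percent of the charge, up and down.

- the power of [Xb] that the first rate follows, about the charge of the oak run; measure it at two percent of Xa made into Xp
- Xp in the ash run at 11 h, as a share of the Xa charged

The first speaker wrote the balance of Xa, the limiting reagent, charged at less than Xb in oak, birch and ash: Xa not yet made into Xp is the charge minus Xp. She proposed carrying 0.168 /h for the oak run as κ, the share of unturned Xa becoming Xp per hour on average up to the reading at 3.8 h, reckoned as the logarithm of charge over Xa unturned, divided by that time. The second speaker read 0.174 /h from the oak reading at 2.2 h. The birch reading at 3.8 h gives 0.216 /h.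

My own reckoning, as secretary: between those runs κ follows Xb with power 0.619, which I take for the first rate too. Carried to the ash charge by the Xb ratio, as oak and birch share 0.100 M of Xa, it gives κ of 0.397 /h and 98.7% at 11 h.

The forecast says 0.6 and 94%, lower than my share, with the warning that “stronger saturation could lower this”.

The ash run gives 95.5% at 11 h, and the power of Xb is 0.62.

    Xa + Xb ⇌ Xi, settled at all times (5.150 /M)
    Xi → Xp (0.4068 /h)

The ash κ comes to 0.281 /h, 1.67 times the oak 0.168 /h, lower than my 0.397 /h and lower than the 0.407 /h at which Xi turns to Xp. Put back on the birch run, its κ of 0.216 /h gives 0.09071 M of Xp at 11 h, where the reading is 0.0916 M.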